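Retrosynthetic cuts, in order: C10–Br and the C9 carbonyl oxygen (back to a 9-methylene-10,11-ene), then C5=C6 (Wittig), which restores a C6–O–C12 lactone; behind it lie C12–O (iodolactonisation), C7–C8 (Johnson–Claisen) and C12–C13 (alkylation of a 2-lithiocyclopentenone ketal).
Enabling feature: the C12 oxygen and C6 are linked through C8 and C7, so a five-membered lactone ring (O, C6, C7, C8, C12) that the target lacks can be cis-fused to the carbocycle C8–C12. It binds the C12–O configuration to the C8 centre and later, as a butenolide, holds C6 cis to C12 across C7=C8.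
Forward: the carbocycle is bought; the ω-chain is attached at C12 and the C6–C7 arm at C8; the temporary lactone ring closes (step 7), is turned into an ene-butenolide and is opened by lactol Wittig olefination, which adds C1–C5 and frees the 12-hydroxyl; C9 oxidation and C10 bromination finish.
Stereochemistry: CBS reduction sets an (R)-carbinol, the [3,3] shift carries it suprafacially to C8, and cis-iodolactonisation relays it to C12, the only stereocentre of the target. 14Z comes from (Z)-oct-2-en-1-ol, 7E from the butenolide ring, 5Z from the unstabilised ylide.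

Key step: step 7

Assumption: atoms are numbered as in prostanoids (C1 ester carbonyl, ring C8–C12, C20 chain end); lactol 18, epoxide 25 and bromohydrin 26 are carried as diastereomer mixtures because those centres are destroyed later.
Remark on descriptors: with C6 cis to C12 the 7,8-alkene is named Z while C9 is CH2 or CHOH and E once C9 is a carbonyl. The descriptors at C12 and the ring fusion in 13–16, 25 and 26 change through CIP priorities alone; the spatial arrangement stays the same.

Step 1
Reactants: 1 (Z)-oct-2-en-1-ol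
Product: 2 (Z)-1-bromooct-2-ene
Conditions: CBr4, PPh3, CH2Cl2, 0 °C
Reagents that add atoms: carbon tetrabromide, BrC(Br)(Br)Br
Why: Appel bromination displaces the alkoxyphosphonium ion by SN2 at the primary carbon under neutral conditions, so neither allylic transposition nor Z-to-E isomerisation is expected.

Step 2
Reactants: 3 2-bromocyclopent-2-en-1-one
Product: 4 6-bromo-1,4-dioxaspiro[4.4]non-6-ene
Conditions: HOCH2CH2OH, p-TsOH (cat.), benzene, reflux, Dean–Stark
Reagents that add atoms: ethylene glycol, OCCO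
Why: Acid-catalysed ketalisation with azeotropic removal of water masks the carbonyl so that the vinyl bromide can be lithiated, and the α-bromo substituent keeps the alkene in place.

Step 3
Reactants: 4 6-bromo-1,4-dioxaspiro[4.4]non-6-ene; 2 (Z)-1-bromooct-2-ene
Product: 7 2-[(Z)-oct-2-en-1-yl]cyclopent-2-en-1-one, via lithio ketal 5 (not isolated), via alkylated ketal 6 (not isolated)
Conditions: n-BuLi, THF, −78 °C; then 2, HMPA, −78 → 0 °C; then 10% aq (CO2H)2, 20 °C
Reagents that add atoms: water, O
Why: Bromine–lithium exchange gives an α-keto vinyl anion equivalent whose SN2 alkylation by the primary allylic bromide attaches the chain at C12 with the ring alkene position fixed and the Z alkene untouched, and mild acid ketal hydrolysis then frees the enone without base that could draw the skipped diene into conjugation.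

Step 4
Reactants: 7 2-[(Z)-oct-2-en-1-yl]cyclopent-2-en-1-one
Product: 8 (R)-2-[(Z)-oct-2-en-1-yl]cyclopent-2-en-1-ol
Conditions: (S)-2-methyl-CBS-oxazaborolidine (20 mol %), catecholborane, toluene, −78 °C
Reagents that add atoms: none
Why: Corey–Bakshi–Shibata reduction, in which the carbonyl binds the catalyst boron anti to the substituted alkene arm (the large group) so that the (S)-catalyst delivers hydride to the face giving the (R)-carbinol, while catecholborane at −78 °C does not hydroborate either alkene.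

Step 5
Reactants: 8 (R)-2-[(Z)-oct-2-en-1-yl]cyclopent-2-en-1-ol; 9 triethyl orthoacetate
Product: 11 ethyl 2-[(1R)-2-[(Z)-oct-2-en-1-yl]cyclopent-2-en-1-yl]acetate, via ketene acetal 10 (not isolated)
Conditions: 9 (excess), EtCO2H (cat.), 140 °C, EtOH distilled off
Reagents that add atoms: none
Why: Johnson–Claisen rearrangement, in which orthoester exchange and loss of ethanol give the ketene acetal whose [3,3] shift across the five-membered ring is necessarily suprafacial, so the carbinol configuration is transferred to the new C8 centre (R) and the ring alkene moves to C11=C12.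

Step 6
Reactants: 11 ethyl 2-[(1R)-2-[(Z)-oct-2-en-1-yl]cyclopent-2-en-1-yl]acetate
Product: 12 2-[(1R)-2-[(Z)-oct-2-en-1-yl]cyclopent-2-en-1-yl]acetic acid
Conditions: LiOH, THF/MeOH/H2O, 20 °C; then 1 M HCl to pH 3
Reagents that add atoms: lithium hydroxide, [Li+].[OH-]
Why: Ester saponification, which cannot epimerise C8 because that centre is not α to the carboxyl group.

Step 7
Reactants: 12 2-[(1R)-2-[(Z)-oct-2-en-1-yl]cyclopent-2-en-1-yl]acetic acid
Product: 13 (3aR,6S,6aS)-6-iodo-6a-[(Z)-oct-2-en-1-yl]hexahydro-2H-cyclopenta[b]furan-2-one (cis-fused; iodine trans to the lactone oxygen)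
Conditions: I2, KI, NaHCO3, THF/H2O, 0 °C, dark; aq Na2S2O3 work-up
Reagents that add atoms: iodine, II
Why: Iodolactonisation (halolactonisation): reversible iodonium formation on the ring alkene is followed by anti attack of the carboxylate at the tertiary carbon C12, forming the C12–O bond. The γ-lactone ring (O, C6, C7, C8, C12) closes in the 5-exo-trig mode. The two-atom arm on C8 can reach C12 only on its own face, so the fusion is cis and the C8 centre alone fixes the C12 configuration; iodine at C11 ends trans to the lactone oxygen because the addition is anti. Attack at C12 and not C11 follows from the Markovnikov preference for the trisubstituted terminus and from the strain of the alternative bridged δ-lactone. The C14=C15 alkene does not interfere, since an iodonium ion there could be captured only through a seven-membered ring and therefore reverts.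

Step 8
Reactants: 13 (3aR,6S,6aS)-6-iodo-6a-[(Z)-oct-2-en-1-yl]hexahydro-2H-cyclopenta[b]furan-2-one
Product: 14 (3aR,6aS)-6a-[(Z)-oct-2-en-1-yl]-3,3a,4,6a-tetrahydro-2H-cyclopenta[b]furan-2-one
Conditions: DBU, THF, reflux
Reagents that add atoms: none
Why: E2 dehydroiodination, in which C12 is quaternary so the only anti-periplanar β-hydrogen lies on C10 and the alkene can form only as C10=C11.

Step 9
Reactants: 14 (3aR,6aS)-6a-[(Z)-oct-2-en-1-yl]-3,3a,4,6a-tetrahydro-2H-cyclopenta[b]furan-2-one
Product: 15 (3R,3aS,6aR)-6a-[(Z)-oct-2-en-1-yl]-3-(phenylselanyl)-3,3a,4,6a-tetrahydro-2H-cyclopenta[b]furan-2-one (PhSe exo; cis to H-3a)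
Conditions: LiN(iPr)2, THF, −78 °C; enolate added to PhSeCl, THF, −78 °C
Reagents that add atoms: benzeneselenenyl chloride, Cl[Se]c1ccccc1
Why: α-Selenenylation of the lactone enolate, where the electrophile enters on the convex face of the cis-fused bicycle and so places selenium cis to the ring-fusion hydrogen on C8, as the following syn elimination requires.

Step 10
Reactants: 15 (3R,3aS,6aR)-6a-[(Z)-oct-2-en-1-yl]-3-(phenylselanyl)-3,3a,4,6a-tetrahydro-2H-cyclopenta[b]furan-2-one
Product: 17 (6aR)-6a-[(Z)-oct-2-en-1-yl]-4,6a-dihydro-2H-cyclopenta[b]furan-2-one, via selenoxide 16 (not isolated)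
Conditions: mCPBA (1 equiv), CH2Cl2, −78 °C; then iPr2NH, −78 → 20 °C
Reagents that add atoms: none
Why: Selenoxide syn-elimination, in which selenium is oxidised far faster than either alkene at −78 °C and the only syn β-hydrogen is the one on C8, so the C7=C8 butenolide that locks C6 cis to C12 is the sole possible alkene, the amine trapping the selenenic acid.

Step 11
Reactants: 17 (6aR)-6a-[(Z)-oct-2-en-1-yl]-4,6a-dihydro-2H-cyclopenta[b]furan-2-one
Product: 18 (6aR)-6a-[(Z)-oct-2-en-1-yl]-4,6a-dihydro-2H-cyclopenta[b]furan-2-ol (anomer mixture)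
Conditions: iBu2AlH (1.1 equiv), CH2Cl2, −78 °C; aq KNaC4H4O6
Reagents that add atoms: none
Why: Partial 1,2-reduction of a lactone to the lactol, where the tetrahedral aluminate is stable at −78 °C and prevents over-reduction, and C12 being quaternary excludes aromatisation to a furan.

Step 12
Reactants: 18 (6aR)-6a-[(Z)-oct-2-en-1-yl]-4,6a-dihydro-2H-cyclopenta[b]furan-2-ol; 19 (4-carboxybutyl)triphenylphosphonium bromide
Product: 21 (5Z,7Z,12R,14Z)-12-hydroxyprosta-5,7,10,14-tetraenoic acid, via phosphorus ylide 20 (not isolated)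
Conditions: 19 (3 equiv), KN(SiMe3)2 (6 equiv), THF, 0 °C; then 18, −78 → 0 °C; pH 5 NaH2PO4 buffer
Reagents that add atoms: none
Why: Wittig olefination of a lactol, in which ring–chain tautomerism supplies the (Z)-γ-hydroxy enal, the unstabilised ylide builds C5=C6 with Z selectivity and releases the C12 alkoxide, and the C7=C8 geometry is inherited from the butenolide ring.

Step 13
Reactants: 21 (5Z,7Z,12R,14Z)-12-hydroxyprosta-5,7,10,14-tetraenoic acid
Product: 22 methyl (5Z,7Z,12R,14Z)-12-hydroxyprosta-5,7,10,14-tetraenoate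
Conditions: Me3SiCHN2, PhMe/MeOH, 0 °C
Reagents that add atoms: (trimethylsilyl)diazomethane, C[Si](C)(C)C=[N+]=[N-]
Why: Methyl esterification by a diazoalkane under neutral conditions, so the acid-labile doubly allylic tertiary alcohol is not ionised.

Step 14
Reactants: 22 methyl (5Z,7Z,12R,14Z)-12-hydroxyprosta-5,7,10,14-tetraenoate
Product: 23 methyl (5Z,7Z,12R,14Z)-12-(triethylsilyloxy)prosta-5,7,10,14-tetraenoate
Conditions: Et3SiOTf, 2,6-lutidine, CH2Cl2, −78 → 0 °C
Reagents that add atoms: triethylsilyl trifluoromethanesulfonate, CC[Si](CC)(CC)OS(=O)(=O)C(F)(F)F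
Why: Silylation of a tertiary alcohol by a silyl triflate under lutidine buffering, which blocks chromate-ester formation and oxidative 1,3-transposition in the next step and epoxy-alcohol migration in the one after.

Step 15
Reactants: 23 methyl (5Z,7Z,12R,14Z)-12-(triethylsilyloxy)prosta-5,7,10,14-tetraenoate
Product: 24 methyl (5Z,7E,12R,14Z)-9-oxo-12-(triethylsilyloxy)prosta-5,7,10,14-tetraenoate
Conditions: t-BuOOH (decane), (C5H5NH)2Cr2O7 (cat.), Celite, PhH, 10 → 20 °C, dark
Reagents that add atoms: tert-butyl hydroperoxide, CC(C)(C)OO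
Why: Chromium-catalysed allylic oxidation of a 1,4-diene to the cross-conjugated dienone, in which C9 carries the only doubly allylic C–H bonds, so hydrogen abstraction by the tert-butylperoxyl radical and collapse of the derived peroxide to the ketone should occur there and spare the singly allylic C4, C13 and C16 methylenes.

Step 16
Reactants: 24 methyl (5Z,7E,12R,14Z)-9-oxo-12-(triethylsilyloxy)prosta-5,7,10,14-tetraenoate
Product: 25 methyl (5Z,7E,12S,14Z)-10,11-epoxy-9-oxo-12-(triethylsilyloxy)prosta-5,7,14-trienoate (epoxide diastereomers)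
Conditions: 30% H2O2, NaOH (cat.), MeOH, −20 °C
Reagents that add atoms: hydrogen peroxide, OO
Why: Weitz–Scheffer nucleophilic epoxidation, where hydroperoxide adds to C11, the β-carbon of the more electrophilic endocyclic enone, and the enolate closes onto oxygen, the isolated 14,15-alkene being inert and the face of attack immaterial because C10 and C11 become sp2 again.

Step 17
Reactants: 25 methyl (5Z,7E,12S,14Z)-10,11-epoxy-9-oxo-12-(triethylsilyloxy)prosta-5,7,14-trienoate
Product: 28 bromovulone I [methyl (5Z,7E,12R,14Z)-10-bromo-12-hydroxy-9-oxoprosta-5,7,10,14-tetraenoate], via bromohydrin 26 (not isolated), via silyl-protected bromoenone 27 (not isolated)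
Conditions: 48% aq HBr, MeCN, 0 → 20 °C, dark
Reagents that add atoms: hydrogen bromide, Br
Why: Acid-mediated opening of an α,β-epoxy ketone by bromide at C10 (the carbonyl-activated α-carbon, C11 being neopentyl), dehydration of the β-hydroxy ketone through its enol to the α-bromo enone and hydrolysis of the silyl ether by the same aqueous acid, with C12 untouched because a cation there would be destabilised by the adjacent enone.

Compound list
1 | (Z)-oct-2-en-1-ol | CCCCC/C=C\CO | starting material
2 | (Z)-1-bromooct-2-ene | CCCCC/C=C\CBr | intermediate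
3 | 2-bromocyclopent-2-en-1-one | O=C1CCC=C1Br | starting material
4 | 6-bromo-1,4-dioxaspiro[4.4]non-6-ene | BrC1=CCCC12OCCO2 | intermediate
5 | 6-lithio-1,4-dioxaspiro[4.4]non-6-ene (lithio ketal; not isolated) | [Li]C1=CCCC12OCCO2 | intermediate
6 | 6-[(Z)-oct-2-en-1-yl]-1,4-dioxaspiro[4.4]non-6-ene (alkylated ketal; not isolated) | CCCCC/C=C\CC1=CCCC12OCCO2 | intermediate
7 | 2-[(Z)-oct-2-en-1-yl]cyclopent-2-en-1-one | CCCCC/C=C\CC1=CCCC1=O | intermediate
8 | (R)-2-[(Z)-oct-2-en-1-yl]cyclopent-2-en-1-ol | CCCCC/C=C\CC1=CCC[C@H]1O | intermediate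
9 | triethyl orthoacetate | CCOC(C)(OCC)OCC | starting material
10 | 1-ethoxyvinyl (1R)-2-[(Z)-oct-2-en-1-yl]cyclopent-2-en-1-yl ether (ketene acetal; not isolated) | CCCCC/C=C\CC1=CCC[C@H]1OC(=C)OCC | intermediate
11 | ethyl 2-[(1R)-2-[(Z)-oct-2-en-1-yl]cyclopent-2-en-1-yl]acetate | CCCCC/C=C\CC1=CCC[C@@H]1CC(=O)OCC | intermediate
12 | 2-[(1R)-2-[(Z)-oct-2-en-1-yl]cyclopent-2-en-1-yl]acetic acid | CCCCC/C=C\CC1=CCC[C@@H]1CC(=O)O | intermediate
13 | (3aR,6S,6aS)-6-iodo-6a-[(Z)-oct-2-en-1-yl]hexahydro-2H-cyclopenta[b]furan-2-one | CCCCC/C=C\C[C@]12OC(=O)C[C@H]1CC[C@@H]2I | intermediate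
14 | (3aR,6aS)-6a-[(Z)-oct-2-en-1-yl]-3,3a,4,6a-tetrahydro-2H-cyclopenta[b]furan-2-one | CCCCC/C=C\C[C@]12OC(=O)C[C@H]1CC=C2 | intermediate
15 | (3R,3aS,6aR)-6a-[(Z)-oct-2-en-1-yl]-3-(phenylselanyl)-3,3a,4,6a-tetrahydro-2H-cyclopenta[b]furan-2-one | CCCCC/C=C\C[C@]12OC(=O)[C@H]([Se]c3ccccc3)[C@H]1CC=C2 | intermediate
16 | Se-oxide of 15 (selenoxide; not isolated) | CCCCC/C=C\C[C@]12OC(=O)[C@H]([Se](=O)c3ccccc3)[C@H]1CC=C2 | intermediate
17 | (6aR)-6a-[(Z)-oct-2-en-1-yl]-4,6a-dihydro-2H-cyclopenta[b]furan-2-one | CCCCC/C=C\C[C@]12OC(=O)C=C1CC=C2 | intermediate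
18 | (6aR)-6a-[(Z)-oct-2-en-1-yl]-4,6a-dihydro-2H-cyclopenta[b]furan-2-ol (anomer mixture) | CCCCC/C=C\C[C@]12OC(O)C=C1CC=C2 | intermediate
19 | (4-carboxybutyl)triphenylphosphonium bromide | OC(=O)CCCC[P+](c1ccccc1)(c1ccccc1)c1ccccc1.[Br-] | starting material
20 | potassium 5-(triphenyl-λ5-phosphanylidene)pentanoate (ylide; not isolated) | [K+].[O-]C(=O)CCCC=P(c1ccccc1)(c1ccccc1)c1ccccc1 | intermediate
21 | (5Z,7Z,12R,14Z)-12-hydroxyprosta-5,7,10,14-tetraenoic acid | CCCCC/C=C\C[C@@]1(O)C=CC/C1=C/C=C\CCCC(=O)O | intermediate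
22 | methyl (5Z,7Z,12R,14Z)-12-hydroxyprosta-5,7,10,14-tetraenoate | CCCCC/C=C\C[C@@]1(O)C=CC/C1=C/C=C\CCCC(=O)OC | intermediate
23 | methyl (5Z,7Z,12R,14Z)-12-(triethylsilyloxy)prosta-5,7,10,14-tetraenoate | CCCCC/C=C\C[C@@]1(O[Si](CC)(CC)CC)C=CC/C1=C/C=C\CCCC(=O)OC | intermediate
24 | methyl (5Z,7E,12R,14Z)-9-oxo-12-(triethylsilyloxy)prosta-5,7,10,14-tetraenoate | CCCCC/C=C\C[C@@]1(O[Si](CC)(CC)CC)C=CC(=O)/C1=C/C=C\CCCC(=O)OC | intermediate
25 | methyl (5Z,7E,12S,14Z)-10,11-epoxy-9-oxo-12-(triethylsilyloxy)prosta-5,7,14-trienoate (epoxide diastereomers) | CCCCC/C=C\C[C@@]1(O[Si](CC)(CC)CC)C2OC2C(=O)/C1=C/C=C\CCCC(=O)OC | intermediate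
26 | methyl (5Z,7E,12S,14Z)-10-bromo-11-hydroxy-9-oxo-12-(triethylsilyloxy)prosta-5,7,14-trienoate (bromohydrin; not isolated) | CCCCC/C=C\C[C@@]1(O[Si](CC)(CC)CC)C(O)C(Br)C(=O)/C1=C/C=C\CCCC(=O)OC | intermediate
27 | methyl (5Z,7E,12R,14Z)-10-bromo-9-oxo-12-(triethylsilyloxy)prosta-5,7,10,14-tetraenoate (not isolated) | CCCCC/C=C\C[C@@]1(O[Si](CC)(CC)CC)C=C(Br)C(=O)/C1=C/C=C\CCCC(=O)OC | intermediate
28 | bromovulone I, methyl (5Z,7E,12R,14Z)-10-bromo-12-hydroxy-9-oxoprosta-5,7,10,14-tetraenoate | CCCCC/C=C\C[C@@]1(O)C=C(Br)C(=O)/C1=C/C=C\CCCC(=O)OC | target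

Total step count: 17. Longest linear sequence: 16 steps (3 to 28 through steps 2–17; the branch from 1 through steps 1 and 3–17 is equally long).

Steps most likely to fail

Step 15. The hydrogen abstraction at C9 gives a radical delocalised over C5, C7, C9 and C11; oxygen may be delivered at a wrong terminus, or bond rotation in that radical may erode the 5Z and 7,8 geometry. The fallback delivers oxygen by an ene/[2,3]-sigmatropic sequence instead. Setting out from 23, SeO2 (cat.) with t-BuOOH in CH2Cl2 at 0 °C should react at the trisubstituted C7=C8 alkene, take hydrogen from C9 and return oxygen to C9 with the alkene back at C7=C8 and C9 trans to C6. This gives methyl (5Z,7Z,12R,14Z)-9-hydroxy-12-(triethylsilyloxy)prosta-5,7,10,14-tetraenoate F1. Oxidation of this doubly allylic secondary alcohol with Dess–Martin periodinane and NaHCO3 in CH2Cl2 comes back to the route at 24.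

Step 17. The strong aqueous acid may trigger competing processes: hydrobromination or isomerisation of the light- and acid-sensitive 5Z,7E-dienone, ester hydrolysis, or incomplete dehydration and desilylation that leave mixtures. The fallback separates the three events under non-protic conditions. Setting out from 25, MgBr2·OEt2 in Et2O at −20 °C opens the epoxide at C10 to bromohydrin 26, which is now isolated. MeSO2Cl and Et3N in CH2Cl2 at 0 °C convert it into methyl (5Z,7E,14Z)-10-bromo-11-(methanesulfonyloxy)-9-oxo-12-(triethylsilyloxy)prosta-5,7,14-trienoate F2, which loses methanesulfonate by base-induced β-elimination with excess Et3N to give 27. HF·pyridine in THF/pyridine at 0 °C then removes the silyl group and comes back to the route at 28.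

Step 12. The ring-opened (Z)-hydroxy-enal has an acidic C9–H and may isomerise through its dienolate under the basic conditions before it is olefinated, or the lactolate may react sluggishly. The fallback olefinates an open-chain, O-silylated enal that cannot re-close. Setting out from 17, iBu2AlH (2.5 equiv) in CH2Cl2 at −78 → 0 °C reduces the butenolide to (2Z)-2-[(2R)-2-hydroxy-2-[(2Z)-oct-2-en-1-yl]cyclopent-3-en-1-ylidene]ethan-1-ol F3. Et3SiOTf and 2,6-lutidine give the bis(triethylsilyl) ether of that diol F4. Swern oxidation (oxalyl chloride, DMSO, then Et3N, −78 → −30 °C) cleaves and oxidises only the primary allylic silyl ether to (2Z)-2-[(2R)-2-[(2Z)-oct-2-en-1-yl]-2-(triethylsilyloxy)cyclopent-3-en-1-ylidene]acetaldehyde F5. Ylide 20 at −78 °C gives (5Z,7Z,12R,14Z)-12-(triethylsilyloxy)prosta-5,7,10,14-tetraenoic acid F6, and Me3SiCHN2 in PhMe/MeOH comes back to the route at 23.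

Further compounds
F1 | step 15 | methyl (5Z,7Z,12R,14Z)-9-hydroxy-12-(triethylsilyloxy)prosta-5,7,10,14-tetraenoate (C9 epimers) | CCCCC/C=C\C[C@@]1(O[Si](CC)(CC)CC)C=CC(O)/C1=C/C=C\CCCC(=O)OC
F2 | step 17 | methyl (5Z,7E,14Z)-10-bromo-11-(methanesulfonyloxy)-9-oxo-12-(triethylsilyloxy)prosta-5,7,14-trienoate | CCCCC/C=C\C[C@@]1(O[Si](CC)(CC)CC)C(OS(C)(=O)=O)C(Br)C(=O)/C1=C/C=C\CCCC(=O)OC
F3 | step 12 | (2Z)-2-[(2R)-2-hydroxy-2-[(2Z)-oct-2-en-1-yl]cyclopent-3-en-1-ylidene]ethan-1-ol | CCCCC/C=C\C[C@@]1(O)C=CC/C1=C/CO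
F4 | step 12 | triethyl{[(2Z)-2-[(2R)-2-[(2Z)-oct-2-en-1-yl]-2-(triethylsilyloxy)cyclopent-3-en-1-ylidene]ethyl]oxy}silane | CCCCC/C=C\C[C@@]1(O[Si](CC)(CC)CC)C=CC/C1=C/CO[Si](CC)(CC)CC
F5 | step 12 | (2Z)-2-[(2R)-2-[(2Z)-oct-2-en-1-yl]-2-(triethylsilyloxy)cyclopent-3-en-1-ylidene]acetaldehyde | CCCCC/C=C\C[C@@]1(O[Si](CC)(CC)CC)C=CC/C1=C/C=O
F6 | step 12 | (5Z,7Z,12R,14Z)-12-(triethylsilyloxy)prosta-5,7,10,14-tetraenoic acid | CCCCC/C=C\C[C@@]1(O[Si](CC)(CC)CC)C=CC/C1=C/C=C\CCCC(=O)O
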